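The plan treats the C3'–C4'–C5'–C6' segment of oxane ring B (C3' oxygenated, C6' quaternary and joined to O1') as a masked 2,5-disubstituted furan. Furan C2 is bonded to the carbinol carbon C2', and furan C5 holds one of the C6' methyl groups. Achmatowicz oxidation of this furyl carbinol, which already contains ring A (C3=C4 alkene, C1 acetate) and the C2' stereocentre, makes the O1'–C6' bond and ring B as a pyranone hemiketal in a single operation. The precursor arises from an Evans aldol, ring-closing metathesis and a chelate-controlled furyl addition. Afterwards C5'–Br comes from face-selective bromination of a C5'=C6' enol ether, C6' is methylated, and ring A is halogenated stepwise via its β-epoxide.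

Key step: step 9

Numbering: ring A = C1 (O), C2, C3 (CH3), C4, C5, C6 (bonded to C2'). Ring B = O1', C2', C3', C4', C5', C6'. On ring A, α is the face carrying the C1 oxygen and the C6–C2' bond, and β is the other face. On ring B, "upper" is the face with the C2'–C6 bond and the C3' oxygen, and "lower" is the face with the C2' methyl group.
Remark: all facial arguments assume that ring A sits in the (half-)chair with the bulky C6 side chain equatorial and the C1 oxygen axial, and ring B in the chair with ring A equatorial at C2'.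

Step 1
Reactants: 1 (S)-4-benzyl-1,3-oxazolidin-2-one; 2 pent-4-enoyl chloride
Product: 3 (S)-4-benzyl-3-(pent-4-enoyl)-1,3-oxazolidin-2-one
Conditions: Et3N, DMAP (10 mol %), CH2Cl2, 0 → 23 °C
Reagents that add atoms: none
Why: N-acylation of the oxazolidinone with an acid chloride under nucleophilic catalysis is routine and installs the auxiliary that will control C6 and C1.

Step 2
Reactants: 4 3-methylbut-3-en-1-ol
Product: 5 3-methylbut-3-enal
Conditions: Dess–Martin periodinane, NaHCO3, CH2Cl2, 0 → 23 °C; filtered solution used at once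
Reagents that add atoms: none
Why: Buffered Dess–Martin oxidation stops at the aldehyde, and the near-neutral medium together with immediate use should keep the 1,1-disubstituted alkene out of conjugation.

Step 3
Reactants: 3 N-pentenoyl oxazolidinone; 5 3-methylbut-3-enal
Product: 7 (S)-4-benzyl-3-[(2S,3R)-3-hydroxy-5-methyl-2-(prop-2-enyl)hex-5-enoyl]-1,3-oxazolidin-2-one, via dibutylboron Z-enolate 6 (not isolated)
Conditions: Bu2BOTf, Et3N, CH2Cl2, −78 → 0 °C; 5, −78 → 0 °C; pH 7 buffer, MeOH, H2O2
Reagents that add atoms: none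
Why: In the Evans syn-aldol reaction the Z-boron enolate reacts through a closed chair transition state on the face remote from the benzyl group, which sets C6 (S) and C1 (R) in the syn relationship that becomes cis on ring A.

Step 4
Reactants: 7 syn-aldol adduct
Product: 8 (S)-4-benzyl-3-{[(1S,6R)-6-hydroxy-4-methylcyclohex-3-en-1-yl]carbonyl}-1,3-oxazolidin-2-one
Conditions: (H2IMes)(PCy3)Cl2Ru=CHPh (second-generation Grubbs catalyst, 3 mol %), CH2Cl2 (0.005 M), 40 °C
Reagents that add atoms: none
Why: Ring-closing metathesis of the monosubstituted and the 1,1-disubstituted alkene closes six-membered ring A with the trisubstituted C3=C4 bond, tolerates the free hydroxyl and touches no stereocentre.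

Step 5
Reactants: 8 ring A imide
Product: 9 (1S,6R)-6-hydroxy-N-methoxy-N,4-dimethylcyclohex-3-ene-1-carboxamide
Conditions: Me(MeO)NH·HCl, AlMe3, CH2Cl2, −10 → 23 °C
Reagents that add atoms: N,O-dimethylhydroxylamine hydrochloride, CNOC.Cl
Why: Aluminium-amide transamination of an aldol imide (Weinreb amide synthesis) is helped by the free β-hydroxyl, attacks the exocyclic carbonyl and releases the auxiliary without epimerising C6.

Step 6
Reactants: 9 Weinreb amide
Product: 10 1-[(1S,6R)-6-hydroxy-4-methylcyclohex-3-en-1-yl]ethanone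
Conditions: MeMgBr (3.5 equiv), THF, −78 → 0 °C; aq. NH4Cl
Reagents that add atoms: methylmagnesium bromide, C[Mg]Br
Why: In the Weinreb ketone synthesis the chelated tetrahedral adduct survives until the mild quench, so addition stops at the ketone and C6 is not exposed to base as a ketone.

Step 7
Reactants: 10 β-hydroxy methyl ketone; 11 2-methylfuran
Product: 14 (1R,6S)-6-[(1S)-1-hydroxy-1-(5-methylfuran-2-yl)ethyl]-3-methylcyclohex-3-en-1-ol, via 5-methyl-2-furyllithium 12 (not isolated), via 5-methyl-2-furylmagnesium bromide 13 (not isolated)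
Conditions: 11, n-BuLi, THF, 0 °C; MgBr2·OEt2, 0 °C; 10 (2.5 equiv of 13 per ketone), −78 → −20 °C; aq. NH4Cl
Reagents that add atoms: none
Why: In this chelation-controlled Grignard addition the first equivalent turns C1–OH into a magnesium alkoxide that ties up the ketone oxygen in a six-membered chelate, and the furyl group attacks the carbonyl face on the side of C6–H, away from C5, which sets C2' (S).

Step 8
Reactants: 14 diol
Product: 15 (1R,6S)-6-[(1S)-1-hydroxy-1-(5-methylfuran-2-yl)ethyl]-3-methylcyclohex-3-en-1-yl acetate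
Conditions: Ac2O, pyridine, DMAP (5 mol %), CH2Cl2, 0 → 23 °C
Reagents that add atoms: acetic anhydride, CC(=O)OC(C)=O
Why: Acylation discriminates cleanly between the secondary C1 hydroxyl and the tertiary furyl carbinol, and it places the acetate of the target so that no protecting-group exchange is needed at C1.

Step 9
Reactants: 15 furyl carbinol acetate
Product: 17 (1R,6S)-6-[(2S)-6-hydroxy-2,6-dimethyl-3-oxo-3,6-dihydro-2H-pyran-2-yl]-3-methylcyclohex-3-en-1-yl acetate (C6' anomers), via Z-enedione 16 (not isolated)
Conditions: NBS (1.05 equiv), NaHCO3, THF–H2O (4:1), 0 °C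
Reagents that add atoms: water, O
Why: Electrophilic bromine adds to the electron-rich furan, water attacks, and loss of HBr opens the heterocycle to the Z-enedione 16. The C2' hydroxyl then adds to the C6' methyl ketone in a 6-exo-trig hemiketalisation that forms O1'–C6' and closes ring B; this is the Achmatowicz rearrangement, which is established for tertiary 5-methylfurfuryl alcohols. The only new stereocentre is the hemiketal carbon C6', which equilibrates under thermodynamic (anomeric) control and is erased in step 16, while C2' keeps its configuration because none of its bonds is broken. The step needs chemoselectivity for the furan over the C3=C4 alkene, which the far higher nucleophilicity of the heteroarene secures when one equivalent of NBS is used at 0 °C. It also needs the acid-labile tertiary furyl carbinol to survive, which the NaHCO3 buffer secures by taking up the HBr.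

Step 10
Reactants: 17 pyranone hemiketal
Product: 18 (1R,6S)-6-[(2S)-6-methoxy-2,6-dimethyl-3-oxo-3,6-dihydro-2H-pyran-2-yl]-3-methylcyclohex-3-en-1-yl acetate (C6' anomers)
Conditions: MeOH, HC(OMe)3, CSA (10 mol %), 0 → 23 °C
Reagents that add atoms: methanol, CO
Why: Acid-catalysed ketalisation through the ring oxocarbenium ion locks ring B shut, so that the hydride steps cannot reach an open-chain dione, and the anomeric mixture is of no consequence.

Step 11
Reactants: 18 enone ketal
Product: 19 (1R,6S)-6-[(2S)-6-methoxy-2,6-dimethyl-3-oxooxan-2-yl]-3-methylcyclohex-3-en-1-yl acetate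
Conditions: [(Ph3P)CuH]6 (3 mol %), PhMe2SiH, t-BuOH, toluene, 23 °C
Reagents that add atoms: none
Why: Copper hydride conjugate reduction saturates only the C4'=C5' bond of the enone and leaves the isolated trisubstituted alkene, the acetate and the ketal alone.

Step 12
Reactants: 19 ketone
Product: 20 (1R,6S)-6-[(2S,3S)-3-hydroxy-6-methoxy-2,6-dimethyloxan-2-yl]-3-methylcyclohex-3-en-1-yl acetate
Conditions: LiBH(s-Bu)3, THF, −78 °C; pH 7 buffer, H2O2
Reagents that add atoms: none
Why: The bulky trialkylborohydride attacks the chair oxan-3-one along the equatorial trajectory and should give the axial, upper-face C3' alcohol (S), while the hindered acetate is inert at −78 °C.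

Step 13
Reactants: 20 axial alcohol
Product: 21 C3' tert-butyldimethylsilyl ether of 20
Conditions: TBSOTf, 2,6-lutidine, CH2Cl2, 0 °C
Reagents that add atoms: tert-butyldimethylsilyl triflate, CC(C)(C)[Si](C)(C)OS(=O)(=O)C(F)(F)F
Why: The silyl triflate silylates even this neopentyl-type axial alcohol and supplies the bulky axial group that has to screen the upper face of ring B in step 15.

Step 14
Reactants: 21 silylated ketal
Product: 22 (1R,6S)-6-[(2S,3S)-3-(tert-butyldimethylsilyloxy)-2,6-dimethyl-3,4-dihydro-2H-pyran-2-yl]-3-methylcyclohex-3-en-1-yl acetate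
Conditions: PPTS (10 mol %), toluene, 110 °C, 4 Å molecular sieves
Reagents that add atoms: none
Why: Acid-catalysed loss of methanol from the ketal under equilibrating conditions should deliver the more stable endocyclic trisubstituted enol ether C5'=C6' and not its exocyclic methylene isomer.

Step 15
Reactants: 22 cyclic enol ether
Product: 23 (2'S,3'S,5'S)-5'-bromo-6'-methoxy ketal: 22 with lower-face Br at C5' and OMe plus CH3 at C6' (C6' anomers)
Conditions: NBS (1.0 equiv), MeOH–CH2Cl2 (1:4), −78 → −40 °C
Reagents that add atoms: N-bromosuccinimide, O=C1CCC(=O)N1Br; methanol, CO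
Why: In this haloalkoxylation of a glycal-type enol ether, bromine attacks the nucleophilic C5' from the lower face because the axial C3' silyl ether screens the upper face (as an axial C4 substituent does in galactals), which sets C5' (S); methanol then caps the C6' oxocarbenium ion and the much less nucleophilic ring A alkene is spared at low temperature.

Step 16
Reactants: 23 bromo ketal
Product: 24 (1R,6S)-6-[(2S,3S,5S)-5-bromo-3-(tert-butyldimethylsilyloxy)-2,6,6-trimethyloxan-2-yl]-3-methylcyclohex-3-en-1-yl acetate
Conditions: AlMe3 (5 equiv), CH2Cl2, −78 → 0 °C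
Reagents that add atoms: trimethylaluminium, C[Al](C)C
Why: Aluminium binds the exposed methoxy oxygen, the tertiary ring oxocarbenium ion forms and takes up a methyl group from the aluminate (SN1 methylation of a ketal, C-glycosidation type), so C6' becomes the non-stereogenic gem-dimethyl carbon while C5' is untouched.

Step 17
Reactants: 24 ring A alkene
Product: 25 (3R,4S)-3,4-β-epoxide of 24
Conditions: mCPBA, CH2Cl2, 0 °C
Reagents that add atoms: 3-chloroperoxybenzoic acid, O=C(OO)c1cccc(Cl)c1
Why: Prilezhaev epoxidation of the only remaining alkene should occur on the β face, anti to the axial C1 acetate that overhangs C3 on the α face, and so places oxygen β at C3 and C4.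

Step 18
Reactants: 25 β-epoxide
Product: 26 (3R,4R)-4α-bromo-3β-hydroxy compound (trans-diequatorial bromohydrin)
Conditions: Li2NiBr4, THF, 0 → 23 °C; pH 7 buffer
Reagents that add atoms: dilithium tetrabromonickelate Li2NiBr4, [Li+].[Li+].[Ni+2].[Br-].[Br-].[Br-].[Br-]
Why: Soft bromide opens the trisubstituted epoxide by SN2 at the secondary carbon C4 from the α face with inversion, the rear of the tertiary C3 being closed by the syn-axial acetate, and this sets the final C4 configuration (R).

Step 19
Reactants: 26 bromohydrin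
Product: 28 C3' tert-butyldimethylsilyl ether of the target (3β-Cl and 4α-Br), via tertiary chlorosulfite 27 (not isolated)
Conditions: SOCl2, CH2Cl2, −20 → 23 °C
Reagents that add atoms: thionyl chloride, O=S(Cl)Cl
Why: The tertiary chlorosulfite ionises and chloride returns on the β face (SNi-type ion-pair collapse), because the α face of the C3 cation is covered by the C4 bromine and the C1 acetate carbonyl, so C3–O is replaced by C3–Cl with retention (R).

Step 20
Reactants: 28 silyl ether
Product: 29 target, (1R,3R,4R,6S)-4-bromo-6-[(2S,3S,5S)-5-bromo-3-hydroxy-2,6,6-trimethyloxan-2-yl]-3-chloro-3-methylcyclohexyl acetate (route numbering)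
Conditions: HF·pyridine, THF, 0 → 23 °C
Reagents that add atoms: none
Why: Fluoride-driven cleavage of the silyl ether in a weakly acidic, non-basic medium frees C3'–OH without acetate migration or loss of HBr or HCl.

Compound list
1 | (S)-4-benzyl-1,3-oxazolidin-2-one | O=C1N[C@@H](Cc2ccccc2)CO1 | starting material
2 | pent-4-enoyl chloride | C=CCCC(=O)Cl | starting material
3 | (S)-4-benzyl-3-(pent-4-enoyl)-1,3-oxazolidin-2-one | C=CCCC(=O)N1[C@@H](Cc2ccccc2)COC1=O | intermediate
4 | 3-methylbut-3-en-1-ol | CC(=C)CCO | starting material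
5 | 3-methylbut-3-enal | CC(=C)CC=O | intermediate
6 | dibutylboron Z-enolate of 3 | C=CC/C=C(\OB(CCCC)CCCC)N1[C@@H](Cc2ccccc2)COC1=O | intermediate
7 | (2S,3R) syn-aldol adduct | C=CC[C@@H]([C@H](O)CC(C)=C)C(=O)N1[C@@H](Cc2ccccc2)COC1=O | intermediate
8 | ring A imide, (1S,6R)-6-hydroxy-4-methylcyclohex-3-enecarbonyl oxazolidinone | O[C@@H]1CC(C)=CC[C@@H]1C(=O)N1[C@@H](Cc2ccccc2)COC1=O | intermediate
9 | ring A Weinreb amide | O[C@@H]1CC(C)=CC[C@@H]1C(=O)N(C)OC | intermediate
10 | ring A β-hydroxy methyl ketone | O[C@@H]1CC(C)=CC[C@@H]1C(C)=O | intermediate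
11 | 2-methylfuran | Cc1ccco1 | starting material
12 | 5-methyl-2-furyllithium | [Li]c1ccc(C)o1 | intermediate
13 | 5-methyl-2-furylmagnesium bromide | Br[Mg]c1ccc(C)o1 | intermediate
14 | furyl carbinol diol (1R,6S,2'S) | O[C@@H]1CC(C)=CC[C@@H]1[C@](C)(O)c1ccc(C)o1 | intermediate
15 | furyl carbinol C1 acetate (precursor of the key step) | CC(=O)O[C@@H]1CC(C)=CC[C@@H]1[C@](C)(O)c1ccc(C)o1 | intermediate
16 | Z-enedione | CC(=O)O[C@@H]1CC(C)=CC[C@@H]1[C@](C)(O)C(=O)/C=C\C(C)=O | intermediate
17 | 6'-hydroxy-6'-methylpyran-3'-one on ring A (C6' anomers) | CC(=O)O[C@@H]1CC(C)=CC[C@@H]1[C@]1(C)OC(C)(O)C=CC1=O | intermediate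
18 | 6'-methoxy enone ketal (C6' anomers) | CC(=O)O[C@@H]1CC(C)=CC[C@@H]1[C@]1(C)OC(C)(OC)C=CC1=O | intermediate
19 | saturated 3'-ketone ketal | CC(=O)O[C@@H]1CC(C)=CC[C@@H]1[C@]1(C)OC(C)(OC)CCC1=O | intermediate
20 | axial (3'S) alcohol | CC(=O)O[C@@H]1CC(C)=CC[C@@H]1[C@]1(C)OC(C)(OC)CC[C@@H]1O | intermediate
21 | C3' TBS ether of 20 | CC(=O)O[C@@H]1CC(C)=CC[C@@H]1[C@]1(C)OC(C)(OC)CC[C@@H]1O[Si](C)(C)C(C)(C)C | intermediate
22 | C5'=C6' cyclic enol ether | CC(=O)O[C@@H]1CC(C)=CC[C@@H]1[C@]1(C)OC(C)=CC[C@@H]1O[Si](C)(C)C(C)(C)C | intermediate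
23 | (5'S)-5'-bromo-6'-methoxy ketal (C6' anomers) | CC(=O)O[C@@H]1CC(C)=CC[C@@H]1[C@]1(C)OC(C)(OC)[C@@H](Br)C[C@@H]1O[Si](C)(C)C(C)(C)C | intermediate
24 | 5'-bromo-6',6'-dimethyl oxane with ring A alkene | CC(=O)O[C@@H]1CC(C)=CC[C@@H]1[C@]1(C)OC(C)(C)[C@@H](Br)C[C@@H]1O[Si](C)(C)C(C)(C)C | intermediate
25 | (3R,4S) ring A β-epoxide | CC(=O)O[C@@H]1C[C@@]2(C)O[C@H]2C[C@@H]1[C@]1(C)OC(C)(C)[C@@H](Br)C[C@@H]1O[Si](C)(C)C(C)(C)C | intermediate
26 | (3R,4R) 4α-bromo-3β-ol | CC(=O)O[C@@H]1C[C@@](C)(O)[C@H](Br)C[C@@H]1[C@]1(C)OC(C)(C)[C@@H](Br)C[C@@H]1O[Si](C)(C)C(C)(C)C | intermediate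
27 | tertiary chlorosulfite of 26 | CC(=O)O[C@@H]1C[C@@](C)(OS(=O)Cl)[C@H](Br)C[C@@H]1[C@]1(C)OC(C)(C)[C@@H](Br)C[C@@H]1O[Si](C)(C)C(C)(C)C | intermediate
28 | C3' TBS ether of the target | CC(=O)O[C@@H]1C[C@@](C)(Cl)[C@H](Br)C[C@@H]1[C@]1(C)OC(C)(C)[C@@H](Br)C[C@@H]1O[Si](C)(C)C(C)(C)C | intermediate
29 | CNP0251357.1 | CC(=O)O[C@@H]1C[C@@](C)(Cl)[C@H](Br)C[C@@H]1[C@]1(C)OC(C)(C)[C@@H](Br)C[C@@H]1O | target

Total step count: 20. Longest linear sequence: 19 steps (steps 1 and 3–20; the branch through step 2 is equally long).

Steps most likely to fail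

Step 18. Attack at C4 runs against the diaxial-opening preference of the locked half-chair. It may therefore be slow and be overtaken by attack of bromide at C3 or by participation of the C1 acetate at C3.
- The fallback sets out from 25 and accepts the stereoelectronically matched opening.
- Dry HBr in Et2O at low temperature should attack C3 from the α face and give the diaxial 3α-bromo-4β-ol F1.
- SOCl2 then activates the axial C4 hydroxyl. The antiperiplanar C3 bromine expels it to form the α-bromonium ion, and chloride enters from the β face.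
- This should give 28 together with the halogen-interchanged diaxial 3α-bromo-4β-chloride F2.
- Heating F2 in chlorobenzene brings about the known diaxial-to-diequatorial 1,2-interchange of vicinal dihalides and converts it into 28, where the route is rejoined.
- In this variant bromine can only end up α and chlorine only β.

Step 19. The C3 cation may lose a proton and give alkenes, or chloride may enter at C4 after bridging by bromine.
- The fallback sets out from 26 and makes use of the elimination.
- The Burgess reagent (benzene, 50 °C) removes water by syn elimination towards the methyl group and gives the 4α-bromo-3-methylidene compound F3.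
- Dry HCl in CH2Cl2 at −20 °C adds in the Markovnikov sense.
- Protonation of the methylidene carbon regenerates the C3 cation with its α face shielded, and chloride adds from the β face to rejoin the route at 28.

Step 16. Ionisation next to the electron-withdrawing bromine may be sluggish, and the oxocarbenium ion may lose a proton instead of accepting methyl.
- The fallback sets out from 22 and forms the quaternary carbon before any bromine is present.
- Dimethyldioxirane (1 equiv, CH2Cl2, −78 °C) epoxidises the enol ether on the lower face to give the 5',6'-epoxide F4.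
- AlMe3 opens F4 in the same flask at C6' and gives the lower-face 5'-alcohol F5.
- Dess–Martin oxidation gives the 5'-ketone F6, and LiBH(s-Bu)3 gives the axial upper-face 5'-alcohol F7.
- An Appel reaction (CBr4, PPh3, toluene) with inversion returns to the route at 24.

Further compounds
F1 | step 18 | (3S,4S) 3α-bromo-4β-ol | CC(=O)O[C@@H]1C[C@](C)(Br)[C@@H](O)C[C@@H]1[C@]1(C)OC(C)(C)[C@@H](Br)C[C@@H]1O[Si](C)(C)C(C)(C)C
F2 | step 18 | (3S,4S) 3α-bromo-4β-chloride | CC(=O)O[C@@H]1C[C@](C)(Br)[C@@H](Cl)C[C@@H]1[C@]1(C)OC(C)(C)[C@@H](Br)C[C@@H]1O[Si](C)(C)C(C)(C)C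
F3 | step 19 | 4α-bromo-3-methylidene compound | CC(=O)O[C@@H]1CC(=C)[C@H](Br)C[C@@H]1[C@]1(C)OC(C)(C)[C@@H](Br)C[C@@H]1O[Si](C)(C)C(C)(C)C
F4 | step 16 | lower-face 5',6'-epoxide of 22 | CC(=O)O[C@@H]1CC(C)=CC[C@@H]1[C@]1(C)O[C@@]2(C)O[C@H]2C[C@@H]1O[Si](C)(C)C(C)(C)C
F5 | step 16 | lower-face 5'-alcohol, 6',6'-dimethyl | CC(=O)O[C@@H]1CC(C)=CC[C@@H]1[C@]1(C)OC(C)(C)[C@@H](O)C[C@@H]1O[Si](C)(C)C(C)(C)C
F6 | step 16 | 5'-ketone | CC(=O)O[C@@H]1CC(C)=CC[C@@H]1[C@]1(C)OC(C)(C)C(=O)C[C@@H]1O[Si](C)(C)C(C)(C)C
F7 | step 16 | upper-face (axial) 5'-alcohol | CC(=O)O[C@@H]1CC(C)=CC[C@@H]1[C@]1(C)OC(C)(C)[C@H](O)C[C@@H]1O[Si](C)(C)C(C)(C)C
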